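**Structural features**

The target is a dihydrochalcone: a 3-(4-methoxyphenyl)propanoyl chain (ring B is the anisyl ring) sits on a hexasubstituted, phloroglucinol-derived benzene (ring A), and ring A is fused to a 2,3-dihydrofuran (ring C; benzofuran numbering O1, C2, C3, C3a, C4 to C7, C7a). Every carbon of ring A is substituted: C3a carries the furan CH2, C4 a free OH, C5 a prenyl group, C6 an OH chelated to the ketone, C7 the acyl chain and C7a the ring oxygen. The only stereocentre is C2 (S), which bears the 2-hydroxypropan-2-yl group; it has no stereogenic neighbour, so its configuration must come from a reagent, auxiliary or catalyst. The fragile elements are the prenyl olefin flanked by two phenols (acid closes it to a chroman, hydrogenation is excluded), the tertiary alcohol β to the aryl ether oxygen, the oxidation-prone ring A and, at the ester stage, an enolisable α-aryloxy C–H at C2. The real difficulty is twofold: setting C2 as one enantiomer, and placing three different carbon substituents (furan CH2, prenyl, acyl) at defined positions of a benzene whose three oxygens are equivalent at the outset. The key step uses the fact that C3 is a benzylic CH2 ortho to the phenolic O1: C3 and C7a are unmasked as the methylene and carbonyl ends of an ortho-quinone methide of ring A, and a one-carbon ylide supplies C2, so both new bonds (C2–C3 and O1–C2) meet at the stereocentre.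

**Logic of the disconnections**

26 from 25: only O–C(acetal) and O–Si bonds are cut. Leaving all protecting groups to the end keeps the phenols and the carbinol inert through the organometallic steps. The demand is an acid mild enough to spare the prenyl group next to two emerging phenols.

25 from 20 and 23: the C7–C(=O) bond is cut. C7 is the last ring C–H of 20 and lies between an acetal oxygen and the ring oxygen, so it can be metalated and acylated; 23 comes from 21 by amide formation (via 22). The demand is that ring metalation beats deprotonation of the prenyl CH2 and that addition to 23 beats its enolisation.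

20 from 17: the C5–CH2(prenyl) bond is cut. C5 lies between two acetal oxygens, the strongest directing pair on the ring, so it should be metalated first (via 18 and 19). The demand is site selectivity for C5 over C7 and allylation without allylic transposition.

17 from 16, and 16 from 14: the O–Si bond and then the two C–CH3 bonds of the carbinol are cut (via 15). The ester of 14 is the handle left by the ring-forming step; the silyl ether removes an acidic, coordinating OH before two lithiations. The demand is that C2, now α to a carbonyl, is not epimerised.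

14 from 5 and 10 (via 11, 12 and 13): C2–C3 and O1–C2 are cut. This removes ring C and the only stereocentre at once and leaves an achiral benzylammonium phenol and a chiral one-carbon reagent. The demand is enantiocontrol by the thiolane leaving group and efficient capture of a transient quinone methide.

5 from 4, 4 from 2, and 2 from 1: the N–CH3 bond, the benzylic C–N bond (via 3) and two O–CH2 acetal bonds are cut. The two ortho hydroxyls of 1 are equivalent, so one protection event desymmetrises the ring and leaves the chelated hydroxyl that becomes O1. The demand is N- over O-methylation and stopping the protection at the bis-ether.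

10 from 8 and 9, 8 from 7, and 7 from 6: the S–CH2 bond, the two ring C–S bonds and the two O–S bonds are cut. The C2-symmetric sulfide has a non-stereogenic sulfur, so one sulfonium salt results. The demand is clean double inversion in the thiolane closure.

**Other disconnections considered**

Alternative 1: The cut is the C7–C7a bond, which unravels ring A into the open-chain methyl 9-(4-methoxyphenyl)-4-(3-methylbut-2-enyl)-3,5,7-trioxononanoate A1. In the forward step Mg(OMe)2 chelates the chain, the carbon between the 5- and 7-ketones attacks the ester carbonyl (Claisen/Dieckmann closure of the carbocycle), and enolisation gives the acylphloroglucinol A2.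
- In its favour: the acyl and prenyl groups come out in the right 1,3-relationship with no protecting groups and no site-selective metalation. On that point it is better than the chosen plan.
- Against it: A1 is a labile polycarbonyl chain that needs several polyanion acylations, and Claisen closure must compete with aldol and pyrone-forming modes.
- Against it, more seriously: A2 contains neither ring C nor C2. A second C-prenylation would be needed to give the bis-prenyl ketone A3, followed by asymmetric epoxidation of one of two equivalent prenyl groups and closure through the ketone-chelated hydroxyl in preference to the more acidic hydroxyl between the prenyl groups. That site selectivity has no obvious control element.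
- Comparison: the alternative builds the carbocycle and defers the stereocentre; the chosen plan keeps the arene of 1 and fixes the heterocycle and C2 early. Step count to A2 would be competitive, but the sequence to the target would probably be longer and less selective.

Alternative 2: The cut is C2–C3. The aryldiazomethane A4, 2-(diazomethyl)-1-[2-methyl-2-(trimethylsilyloxy)propoxy]-3,5-bis(triisopropylsilyloxy)benzene, would be decomposed by the divalent rhodium carboxylate Rh2(PTAD)4, as the enantiomer required for the (S) product. The metal carbene at the future C3 would insert into one enantiotopic C–H of the OCH2 group to give the dihydrobenzofuran A5.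
- In its favour: chirality is catalytic and not stoichiometric, the protected hydroxyisopropyl group is in place from the start, and no enolisable α-aryloxy ester is ever formed. On these three points it is better than the chosen plan.
- Equal: enantiocontrol would be as untested as in the chosen plan.
- Against it: A4 is a mono-aryl, hydrogen-bearing donor carbene precursor. Such diazo compounds tend to azine formation and carbene dimerisation, and reliable asymmetric insertion is established mainly for carbenes with a second stabilising substituent.
- Against it: the C–H to be attacked is on a neopentyl-type carbon next to a bulky silyloxy group, and the methine C–H bonds of the neighbouring silyl ether are competing insertion sites.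
- Against it: the silyl ethers of A5 are poor directing groups, so the C5 and C7 substituents would require a protecting-group exchange first.
- Comparison: one ring bond is formed where the chosen plan forms two, and the step count would be similar or slightly higher.

Alternative 3: The cuts are C6–O and C7–C(acyl). CsF would convert the silyl triflate A6 into the aryne A7. The carboxylate of 21 would add through oxygen at C6 (the position distal to the C7a oxygen), and the C7 anion would take over the acyl group to give the hydroxy ketone A8.
- In its favour: the acyl group is delivered intramolecularly and site-specifically without an organolithium next to the prenyl group. On that point it is equal or better than the Weinreb acylation of the chosen plan.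
- Against it: A6 must already contain ring C, the C2 stereocentre, the prenyl group, a C7 silyl group and a C6 hydroxyl differentiated from the C4 oxygen. The stereochemical problem is therefore not addressed, and an oxygen already present in any phloroglucinol precursor is removed and reinstalled.
- Against it: protonation of the aryl anion by the acid would stop at the aryl ester, and the prenyl group next to the triple bond of A7 invites an intramolecular ene reaction.
- Comparison: no ring is closed and none of the target's real difficulties is solved; the route would be clearly longer than the chosen plan.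

Key step: step 7

Assumption on the sense of induction: the (2S,5S)-thiolanium ylide is taken to favour closure to the (S)-ester. If the sense proves opposite, (2S,5S)-hexane-2,5-diol is used in step 4 and nothing else changes.

Remark on descriptors and design: double inversion turns the (2R,5R)-diol into the (2S,5S)-thiolane. The (S) descriptor of the ester carries through to the target because the ranking at C2 (O1 > carbonyl or carbinol carbon > C3 > H) never changes. The ylide is made in the flask from its stable sulfonium salt, and the tertiary alcohol is silylated before the two lithiations.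

**Route**

Step 1
Reactants: 1 2,4,6-trihydroxybenzaldehyde
Product: 2 2-hydroxy-4,6-bis(methoxymethoxy)benzaldehyde
Conditions: MOMCl (2.2 equiv), i-Pr2NEt, CH2Cl2, 0 °C → rt
Reagents that add atoms: chloromethyl methyl ether, COCCl
Why: Base-mediated O-alkylation (acetal protection); the two ortho hydroxyls are equivalent and the one that remains is hydrogen-bonded to the aldehyde and poorly nucleophilic, so the reaction should stop at the 4,6-bis-ether.

Step 2
Reactants: 2 2-hydroxy-4,6-bis(methoxymethoxy)benzaldehyde
Product: 4 2-[(dimethylamino)methyl]-3,5-bis(methoxymethoxy)phenol, via iminium acetate 3 (not isolated)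
Conditions: Me2NH (2 M in THF), NaBH(OAc)3, AcOH (1 equiv), ClCH2CH2Cl, rt
Reagents that add atoms: dimethylamine, CNC
Why: Reductive amination; the ortho hydroxyl assists iminium formation and the mild acetoxyborohydride reduces the iminium faster than the deactivated aldehyde, while the acetals tolerate the weak acid.

Step 3
Reactants: 4 2-[(dimethylamino)methyl]-3,5-bis(methoxymethoxy)phenol
Product: 5 [2-hydroxy-4,6-bis(methoxymethoxy)benzyl]trimethylammonium iodide
Conditions: MeI (3 equiv), MeCN, rt, dark; Et2O precipitation
Reagents that add atoms: iodomethane, CI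
Why: Menshutkin quaternisation; without added base the tertiary amine is far more nucleophilic than the neutral phenol, so N-methylation should be selective, and the salt is stored cold and used promptly because it is the latent quinone methide.

Step 4
Reactants: 6 (2R,5R)-hexane-2,5-diol
Product: 7 (2R,5R)-hexane-2,5-diyl dimethanesulfonate
Conditions: MsCl, Et3N, CH2Cl2, 0 °C
Reagents that add atoms: methanesulfonyl chloride, CS(=O)(=O)Cl
Why: O-sulfonylation; no bond to either carbinol carbon is broken, so both centres keep the (R) configuration.

Step 5
Reactants: 7 (2R,5R)-hexane-2,5-diyl dimethanesulfonate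
Product: 8 (2S,5S)-2,5-dimethylthiolane
Conditions: Na2S·9H2O, EtOH, rt → 50 °C
Reagents that add atoms: sodium sulfide, [Na+].[Na+].[S-2]
Why: Double SN2 displacement (intermolecular, then 5-exo-tet) with inversion at both carbons, which should give the trans, C2-symmetric (2S,5S)-sulfide.

Step 6
Reactants: 8 (2S,5S)-2,5-dimethylthiolane; 9 methyl bromoacetate
Product: 10 (2S,5S)-1-(2-methoxy-2-oxoethyl)-2,5-dimethylthiolan-1-ium bromide
Conditions: acetone (concentrated), rt, 3 d
Reagents that add atoms: none
Why: S-alkylation of a sulfide with an activated α-halo ester; the two carbons flanking sulfur are homochiral, so sulfur is not a stereocentre and a single salt should form.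

Step 7
Reactants: 5 [2-hydroxy-4,6-bis(methoxymethoxy)benzyl]trimethylammonium iodide; 10 (2S,5S)-1-(2-methoxy-2-oxoethyl)-2,5-dimethylthiolan-1-ium bromide
Product: 14 methyl (2S)-4,6-bis(methoxymethoxy)-2,3-dihydro-1-benzofuran-2-carboxylate, via thiolanium ylide 11 (not isolated), via ortho-quinone methide 12 (not isolated), via sulfonium phenoxide betaine 13 (not isolated)
Conditions: 10 (1.3 equiv), Cs2CO3 (3 equiv), MeCN, 0 °C; then 5 in portions, 0 °C → rt
Reagents that add atoms: none
Why: Proposed new method: the [4+1] annulation of ortho-quinone methides with ester-stabilised sulfonium ylides (a Michael-initiated ring closure) is the closest known reaction type and forms exactly these bonds, while the enantiocontrol by a C2-symmetric thiolanium ylide on a methide with an unsubstituted CH2 terminus is the untested extension. Cs2CO3 converts 10 into ylide 11 and the phenol of 5 into a phenoxide that expels NMe3 to give methide 12; 11 adds 1,4 to the exocyclic CH2 (forming C2–C3 and restoring the arene) to give betaine 13. The phenoxide of 13 then displaces the thiolane at the ester-bearing carbon in a 5-exo-tet SN2 step with inversion, forming O1–C2 and closing the dihydrofuran. C2 becomes stereogenic only in the C–C bond formation, and its α-sulfonio ester C–H is acidic enough for the two epimers of 13 to interconvert through the substituted ylide faster than either closes. The two displacement transition states are diastereomeric because the leaving thiolane carries trans methyl groups next to sulfur, so one epimer, taken to be the one with the (R)-sulfonium carbon, should close preferentially and by inversion give (S)-14 (Curtin–Hammett control). Regioselectivity is not an issue because 12 has one electrophilic carbon and one phenoxide oxygen; the chemoselectivity needed is ylide capture ahead of methide self-condensation, secured by keeping 11 in excess and feeding 5 slowly. The mild heterogeneous carbonate at or below room temperature should leave the less acidic α-aryloxy ester C–H of 14 untouched.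

Step 8
Reactants: 14 methyl (2S)-4,6-bis(methoxymethoxy)-2,3-dihydro-1-benzofuran-2-carboxylate
Product: 16 2-[(2S)-4,6-bis(methoxymethoxy)-2,3-dihydro-1-benzofuran-2-yl]propan-2-ol, via methyl ketone 15 (not isolated)
Conditions: MeMgBr (3.5 equiv), anhydrous CeCl3, THF, −78 → 0 °C
Reagents that add atoms: methylmagnesium bromide, C[Mg]Br
Why: Double addition of a cerium-modified Grignard reagent to the ester; the low basicity of the organocerium species should suppress enolisation of 14 and of the transient α-aryloxy ketone 15, so C2 stays (S).

Step 9
Reactants: 16 2-[(2S)-4,6-bis(methoxymethoxy)-2,3-dihydro-1-benzofuran-2-yl]propan-2-ol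
Product: 17 triethyl({2-[(2S)-4,6-bis(methoxymethoxy)-2,3-dihydro-1-benzofuran-2-yl]propan-2-yl}oxy)silane
Conditions: TESOTf (1.2 equiv), 2,6-lutidine, CH2Cl2, −78 → 0 °C
Reagents that add atoms: triethylsilyl trifluoromethanesulfonate, CC[Si](CC)(CC)OS(=O)(=O)C(F)(F)F
Why: Silylation of a tertiary alcohol with a silyl triflate and a hindered base; at low temperature O–H silylation should be much faster than attack on the aryl acetals, and the ether removes an acidic, coordinating group before the lithiations and leaves with the acetals in the last step.

Step 10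
Reactants: 17 triethyl({2-[(2S)-4,6-bis(methoxymethoxy)-2,3-dihydro-1-benzofuran-2-yl]propan-2-yl}oxy)silane
Product: 20 triethyl({2-[(2S)-4,6-bis(methoxymethoxy)-5-(3-methylbut-2-enyl)-2,3-dihydro-1-benzofuran-2-yl]propan-2-yl}oxy)silane, via C5 aryllithium 18 (not isolated), via C5 arylcopper 19 (not isolated)
Conditions: n-BuLi (1.2 equiv), THF, 0 °C; CuBr·SMe2, −40 °C; prenyl bromide, −40 °C → rt
Reagents that add atoms: 1-bromo-3-methylbut-2-ene (prenyl bromide), CC(C)=CCBr
Why: Directed ortho-metalation followed by copper-mediated allylation; C5 is the only position flanked by two chelating acetal oxygens and should be lithiated in preference to C7, and the arylcopper should couple at the primary carbon of prenyl bromide without allylic transposition.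

Step 11
Reactants: 21 3-(4-methoxyphenyl)propanoic acid
Product: 23 N-methoxy-3-(4-methoxyphenyl)-N-methylpropanamide, via acyl imidazole 22 (not isolated)
Conditions: CDI, CH2Cl2, rt; then MeNHOMe·HCl, rt
Reagents that add atoms: N,O-dimethylhydroxylamine hydrochloride, CNOC.Cl
Why: Carboxyl activation as the acyl imidazole and aminolysis to the Weinreb amide, a standard amide-bond formation.

Step 12
Reactants: 20 triethyl({2-[(2S)-4,6-bis(methoxymethoxy)-5-(3-methylbut-2-enyl)-2,3-dihydro-1-benzofuran-2-yl]propan-2-yl}oxy)silane; 23 N-methoxy-3-(4-methoxyphenyl)-N-methylpropanamide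
Product: 25 1-[(2S)-4,6-bis(methoxymethoxy)-5-(3-methylbut-2-enyl)-2-[2-(triethylsilyloxy)propan-2-yl]-2,3-dihydro-1-benzofuran-7-yl]-3-(4-methoxyphenyl)propan-1-one, via C7 aryllithium 24 (not isolated)
Conditions: n-BuLi (1.2 equiv), TMEDA, THF, −20 → 0 °C; then 23, −78 → 0 °C; aq. NH4Cl
Reagents that add atoms: none
Why: Directed ortho-metalation and Weinreb ketone synthesis; C7 is the only ring C–H left and is activated by the C6 acetal and the ring oxygen, and the chelated tetrahedral adduct of the Weinreb amide should prevent over-addition.

Step 13
Reactants: 25 1-[(2S)-4,6-bis(methoxymethoxy)-5-(3-methylbut-2-enyl)-2-[2-(triethylsilyloxy)propan-2-yl]-2,3-dihydro-1-benzofuran-7-yl]-3-(4-methoxyphenyl)propan-1-one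
Product: 26 1-[(2S)-4,6-dihydroxy-2-(2-hydroxypropan-2-yl)-5-(3-methylbut-2-enyl)-2,3-dihydro-1-benzofuran-7-yl]-3-(4-methoxyphenyl)propan-1-one (CNP0150199.1)
Conditions: HCl (1.25 M in MeOH), 0 °C → rt; NaHCO3 quench
Reagents that add atoms: none
Why: Acid-catalysed acetal exchange and silyl ether methanolysis; the ketone-chelated C6 acetal and the silyl ether should cleave first and the C4 acetal last, and dilute methanolic acid at or below room temperature is the usual way to free prenylated phenols without cyclisation.

**Compound list**

1 | 2,4,6-trihydroxybenzaldehyde | O=Cc1c(O)cc(O)cc1O | starting material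
2 | 2-hydroxy-4,6-bis(methoxymethoxy)benzaldehyde | O=Cc1c(O)cc(OCOC)cc1OCOC | intermediate
3 | [2-hydroxy-4,6-bis(methoxymethoxy)benzylidene]dimethyliminium acetate | CC(=O)[O-].C[N+](C)=Cc1c(O)cc(OCOC)cc1OCOC | intermediate (not isolated)
4 | 2-[(dimethylamino)methyl]-3,5-bis(methoxymethoxy)phenol | CN(C)Cc1c(O)cc(OCOC)cc1OCOC | intermediate
5 | [2-hydroxy-4,6-bis(methoxymethoxy)benzyl]trimethylammonium iodide | C[N+](C)(C)Cc1c(O)cc(OCOC)cc1OCOC.[I-] | intermediate
6 | (2R,5R)-hexane-2,5-diol | C[C@@H](O)CC[C@@H](C)O | starting material
7 | (2R,5R)-hexane-2,5-diyl dimethanesulfonate | C[C@@H](OS(C)(=O)=O)CC[C@@H](C)OS(C)(=O)=O | intermediate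
8 | (2S,5S)-2,5-dimethylthiolane | C[C@H]1CC[C@H](C)S1 | intermediate
9 | methyl bromoacetate | COC(=O)CBr | starting material
10 | (2S,5S)-1-(2-methoxy-2-oxoethyl)-2,5-dimethylthiolan-1-ium bromide | C[C@H]1CC[C@H](C)[S+]1CC(=O)OC.[Br-] | intermediate
11 | ylide of methyl 2-[(2S,5S)-2,5-dimethylthiolan-1-ium-1-yl]acetate | C[C@H]1CC[C@H](C)[S+]1[CH-]C(=O)OC | intermediate (not isolated)
12 | 3,5-bis(methoxymethoxy)-6-methylidenecyclohexa-2,4-dien-1-one | C=C1C(=O)C=C(OCOC)C=C1OCOC | intermediate (not isolated)
13 | 2-{(2R)-2-[(2S,5S)-2,5-dimethylthiolan-1-ium-1-yl]-3-methoxy-3-oxopropyl}-3,5-bis(methoxymethoxy)phenolate (the epimer that closes) | C[C@H]1CC[C@H](C)[S+]1[C@H](Cc1c([O-])cc(OCOC)cc1OCOC)C(=O)OC | intermediate (not isolated)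
14 | methyl (2S)-4,6-bis(methoxymethoxy)-2,3-dihydro-1-benzofuran-2-carboxylate | COCOc1cc(OCOC)c2C[C@@H](C(=O)OC)Oc2c1 | intermediate
15 | 1-[(2S)-4,6-bis(methoxymethoxy)-2,3-dihydro-1-benzofuran-2-yl]ethan-1-one | COCOc1cc(OCOC)c2C[C@@H](C(C)=O)Oc2c1 | intermediate (not isolated)
16 | 2-[(2S)-4,6-bis(methoxymethoxy)-2,3-dihydro-1-benzofuran-2-yl]propan-2-ol | COCOc1cc(OCOC)c2C[C@@H](C(C)(C)O)Oc2c1 | intermediate
17 | triethyl({2-[(2S)-4,6-bis(methoxymethoxy)-2,3-dihydro-1-benzofuran-2-yl]propan-2-yl}oxy)silane | COCOc1cc(OCOC)c2C[C@@H](C(C)(C)O[Si](CC)(CC)CC)Oc2c1 | intermediate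
18 | 5-lithio derivative of 17 | COCOc1c([Li])c(OCOC)c2C[C@@H](C(C)(C)O[Si](CC)(CC)CC)Oc2c1 | intermediate (not isolated)
19 | 5-cuprio derivative of 17 | COCOc1c([Cu])c(OCOC)c2C[C@@H](C(C)(C)O[Si](CC)(CC)CC)Oc2c1 | intermediate (not isolated)
20 | triethyl({2-[(2S)-4,6-bis(methoxymethoxy)-5-(3-methylbut-2-enyl)-2,3-dihydro-1-benzofuran-2-yl]propan-2-yl}oxy)silane | COCOc1c(CC=C(C)C)c(OCOC)c2C[C@@H](C(C)(C)O[Si](CC)(CC)CC)Oc2c1 | intermediate
21 | 3-(4-methoxyphenyl)propanoic acid | COc1ccc(CCC(=O)O)cc1 | starting material
22 | 1-(1H-imidazol-1-yl)-3-(4-methoxyphenyl)propan-1-one | COc1ccc(CCC(=O)n2ccnc2)cc1 | intermediate (not isolated)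
23 | N-methoxy-3-(4-methoxyphenyl)-N-methylpropanamide | COc1ccc(CCC(=O)N(C)OC)cc1 | intermediate
24 | 7-lithio derivative of 20 | COCOc1c(CC=C(C)C)c(OCOC)c2C[C@@H](C(C)(C)O[Si](CC)(CC)CC)Oc2c1[Li] | intermediate (not isolated)
25 | 1-[(2S)-4,6-bis(methoxymethoxy)-5-(3-methylbut-2-enyl)-2-[2-(triethylsilyloxy)propan-2-yl]-2,3-dihydro-1-benzofuran-7-yl]-3-(4-methoxyphenyl)propan-1-one | COCOc1c(CC=C(C)C)c(OCOC)c2C[C@@H](C(C)(C)O[Si](CC)(CC)CC)Oc2c1C(=O)CCc1ccc(OC)cc1 | intermediate
26 | 1-[(2S)-4,6-dihydroxy-2-(2-hydroxypropan-2-yl)-5-(3-methylbut-2-enyl)-2,3-dihydro-1-benzofuran-7-yl]-3-(4-methoxyphenyl)propan-1-one | COc1ccc(CCC(=O)c2c(O)c(CC=C(C)C)c(O)c3c2O[C@H](C(C)(C)O)C3)cc1 | target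

**Step count and least certain steps**

Total: 13 steps. Longest linear sequence: 9 steps (steps 1, 2, 3, 7, 8, 9, 10, 12, 13; the branch through steps 4, 5, 6 is equally long).

Step 7 (key step; bears the label Proposed new method). The most likely failure is poor discrimination between the two epimeric betaines in the ring-closing displacement, giving low enantiomeric purity. Base-mediated enolisation of the product or self-condensation of the methide before ylide capture could add to this. The fallback uses known chemistry only, sets out from 5 and returns to the route at 16, bypassing 14. Excess Me2C=CHMgBr in THF should deprotonate 5, release the same methide and add to its CH2 terminus to give 3,5-bis(methoxymethoxy)-2-(3-methylbut-2-enyl)phenol F1. Silylation (i-Pr3SiCl, imidazole, DMF) gives [3,5-bis(methoxymethoxy)-2-(3-methylbut-2-enyl)phenoxy]tri(propan-2-yl)silane F2. Shi epoxidation then gives (2-{[(2R)-3,3-dimethyloxiran-2-yl]methyl}-3,5-bis(methoxymethoxy)phenoxy)tri(propan-2-yl)silane F3. It uses the fructose-derived ketone of the series that delivers the (R)-epoxide (expected to be the D-fructose-derived one), KHSO5 as its triple salt with KHSO4 and K2SO4, K2CO3 buffer, MeCN/CH2(OMe)2/H2O, 0 °C. TBAF in THF frees the phenoxide, which opens the epoxide 5-exo-tet at the secondary carbon with inversion and should give 16 as the (S) enantiomer.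

Step 10. The most likely failure is incomplete site selectivity in the metalation: the ring oxygen together with the C6 acetal may direct some lithiation to C7. Allylic transposition in the coupling is a lesser risk. The fallback sets out from 17 and returns at 26; it reverses the order of events and uses electrophilic substitution for the first ring functionalisation. NBS (1 equiv, CH2Cl2, −78 °C) should brominate the less hindered position next to the ring oxygen (the counterpart of C8 bromination in 5,7-dialkoxyflavans). This gives ({2-[(2S)-7-bromo-4,6-bis(methoxymethoxy)-2,3-dihydro-1-benzofuran-2-yl]propan-2-yl}oxy)triethylsilane F4. Bromine–lithium exchange (n-BuLi, THF, −78 °C) and acylation with 23 give 1-[(2S)-4,6-bis(methoxymethoxy)-2-[2-(triethylsilyloxy)propan-2-yl]-2,3-dihydro-1-benzofuran-7-yl]-3-(4-methoxyphenyl)propan-1-one F5. Methanolic HCl, now with no olefin in the molecule, gives 1-[(2S)-4,6-dihydroxy-2-(2-hydroxypropan-2-yl)-2,3-dihydro-1-benzofuran-7-yl]-3-(4-methoxyphenyl)propan-1-one F6. C-Prenylation at the only free ring carbon, C5 (prenyl bromide, aqueous KOH, 0 °C), gives 26; this classical alkylation is expected to be modest in efficiency but unambiguous in position.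

Step 12. The most likely failure is proton transfer in place of addition: the hindered, doubly ortho-substituted aryllithium may enolise the Weinreb amide. Metalation may also stray to the benzylic–allylic CH2 of the prenyl group; the fallback of step 10 avoids that second problem altogether. The fallback here sets out from 20 and returns at 25; it forms the ketone from the other side of the carbonyl. The same lithiation is quenched with DMF (small and non-enolisable) to give (2S)-4,6-bis(methoxymethoxy)-5-(3-methylbut-2-enyl)-2-[2-(triethylsilyloxy)propan-2-yl]-2,3-dihydro-1-benzofuran-7-carbaldehyde F7. Addition of 4-MeOC6H4CH2CH2MgBr in THF gives 1-[(2S)-4,6-bis(methoxymethoxy)-5-(3-methylbut-2-enyl)-2-[2-(triethylsilyloxy)propan-2-yl]-2,3-dihydro-1-benzofuran-7-yl]-3-(4-methoxyphenyl)propan-1-ol F8 (both carbinol epimers, of no consequence). Dess–Martin periodinane oxidation gives 25.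

Step 13. The most likely failure is acid-promoted cyclisation of the prenyl group onto a flanking phenol as it is unmasked; ionisation of the tertiary alcohol is a lesser risk. The fallback sets out from 25 and returns at 26; it replaces Brønsted-acid acetal cleavage by silyl exchange. TMSOTf with 2,2'-bipyridyl in CH2Cl2 at 0 °C should convert both aryl acetals into aryl trimethylsilyl ethers under non-acidic conditions, giving 1-[(2S)-5-(3-methylbut-2-enyl)-2-[2-(triethylsilyloxy)propan-2-yl]-4,6-bis(trimethylsilyloxy)-2,3-dihydro-1-benzofuran-7-yl]-3-(4-methoxyphenyl)propan-1-one F9. HF·pyridine buffered with pyridine in THF then removes the three silyl groups and gives 26.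

**Further compounds**

F1 | step 7 | 3,5-bis(methoxymethoxy)-2-(3-methylbut-2-enyl)phenol | CC(C)=CCc1c(O)cc(OCOC)cc1OCOC
F2 | step 7 | [3,5-bis(methoxymethoxy)-2-(3-methylbut-2-enyl)phenoxy]tri(propan-2-yl)silane | CC(C)=CCc1c(O[Si](C(C)C)(C(C)C)C(C)C)cc(OCOC)cc1OCOC
F3 | step 7 | (2-{[(2R)-3,3-dimethyloxiran-2-yl]methyl}-3,5-bis(methoxymethoxy)phenoxy)tri(propan-2-yl)silane | CC1(C)O[C@@H]1Cc1c(O[Si](C(C)C)(C(C)C)C(C)C)cc(OCOC)cc1OCOC
F4 | step 10 | ({2-[(2S)-7-bromo-4,6-bis(methoxymethoxy)-2,3-dihydro-1-benzofuran-2-yl]propan-2-yl}oxy)triethylsilane | COCOc1cc(OCOC)c2C[C@@H](C(C)(C)O[Si](CC)(CC)CC)Oc2c1Br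
F5 | step 10 | 1-[(2S)-4,6-bis(methoxymethoxy)-2-[2-(triethylsilyloxy)propan-2-yl]-2,3-dihydro-1-benzofuran-7-yl]-3-(4-methoxyphenyl)propan-1-one | COCOc1cc(OCOC)c2C[C@@H](C(C)(C)O[Si](CC)(CC)CC)Oc2c1C(=O)CCc1ccc(OC)cc1
F6 | step 10 | 1-[(2S)-4,6-dihydroxy-2-(2-hydroxypropan-2-yl)-2,3-dihydro-1-benzofuran-7-yl]-3-(4-methoxyphenyl)propan-1-one | COc1ccc(CCC(=O)c2c(O)cc(O)c3c2O[C@H](C(C)(C)O)C3)cc1
F7 | step 12 | (2S)-4,6-bis(methoxymethoxy)-5-(3-methylbut-2-enyl)-2-[2-(triethylsilyloxy)propan-2-yl]-2,3-dihydro-1-benzofuran-7-carbaldehyde | COCOc1c(CC=C(C)C)c(OCOC)c2C[C@@H](C(C)(C)O[Si](CC)(CC)CC)Oc2c1C=O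
F8 | step 12 | 1-[(2S)-4,6-bis(methoxymethoxy)-5-(3-methylbut-2-enyl)-2-[2-(triethylsilyloxy)propan-2-yl]-2,3-dihydro-1-benzofuran-7-yl]-3-(4-methoxyphenyl)propan-1-ol (both carbinol epimers) | COCOc1c(CC=C(C)C)c(OCOC)c2C[C@@H](C(C)(C)O[Si](CC)(CC)CC)Oc2c1C(O)CCc1ccc(OC)cc1
F9 | step 13 | 1-[(2S)-5-(3-methylbut-2-enyl)-2-[2-(triethylsilyloxy)propan-2-yl]-4,6-bis(trimethylsilyloxy)-2,3-dihydro-1-benzofuran-7-yl]-3-(4-methoxyphenyl)propan-1-one | C[Si](C)(C)Oc1c(CC=C(C)C)c(O[Si](C)(C)C)c2C[C@@H](C(C)(C)O[Si](CC)(CC)CC)Oc2c1C(=O)CCc1ccc(OC)cc1
A1 | alternative 1 | methyl 9-(4-methoxyphenyl)-4-(3-methylbut-2-enyl)-3,5,7-trioxononanoate | COC(=O)CC(=O)C(CC=C(C)C)C(=O)CC(=O)CCc1ccc(OC)cc1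
A2 | alternative 1 | 1-[2,4,6-trihydroxy-3-(3-methylbut-2-enyl)phenyl]-3-(4-methoxyphenyl)propan-1-one | COc1ccc(CCC(=O)c2c(O)cc(O)c(CC=C(C)C)c2O)cc1
A3 | alternative 1 | 1-[2,4,6-trihydroxy-3,5-bis(3-methylbut-2-enyl)phenyl]-3-(4-methoxyphenyl)propan-1-one | COc1ccc(CCC(=O)c2c(O)c(CC=C(C)C)c(O)c(CC=C(C)C)c2O)cc1
A4 | alternative 2 | 2-(diazomethyl)-1-[2-methyl-2-(trimethylsilyloxy)propoxy]-3,5-bis(triisopropylsilyloxy)benzene | [N-]=[N+]=Cc1c(OCC(C)(C)O[Si](C)(C)C)cc(O[Si](C(C)C)(C(C)C)C(C)C)cc1O[Si](C(C)C)(C(C)C)C(C)C
A5 | alternative 2 | (S)-4,6-bis(triisopropylsilyloxy)-2-[2-(trimethylsilyloxy)propan-2-yl]-2,3-dihydrobenzofuran | CC(C)[Si](Oc1cc(O[Si](C(C)C)(C(C)C)C(C)C)c2C[C@@H](C(C)(C)O[Si](C)(C)C)Oc2c1)(C(C)C)C(C)C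
A6 | alternative 3 | (2S)-4-(methoxymethoxy)-2-[2-(methoxymethoxy)propan-2-yl]-5-(3-methylbut-2-enyl)-7-(trimethylsilyl)-2,3-dihydro-1-benzofuran-6-yl trifluoromethanesulfonate | COCOc1c(CC=C(C)C)c(OS(=O)(=O)C(F)(F)F)c([Si](C)(C)C)c2O[C@H](C(C)(C)OCOC)Cc12
A7 | alternative 3 | (2S)-6,7-didehydro-4-(methoxymethoxy)-2-[2-(methoxymethoxy)propan-2-yl]-5-(3-methylbut-2-enyl)-2,3-dihydro-1-benzofuran (aryne) | COCOC1=C(CC=C(C)C)C#CC2=C1C[C@@H](C(C)(C)OCOC)O2
A8 | alternative 3 | (S)-1-[6-hydroxy-4-(methoxymethoxy)-2-[2-(methoxymethoxy)propan-2-yl]-5-(3-methylbut-2-enyl)-2,3-dihydrobenzofuran-7-yl]-3-(4-methoxyphenyl)propan-1-one | COCOc1c(CC=C(C)C)c(O)c(C(=O)CCc3ccc(OC)cc3)c2O[C@H](C(C)(C)OCOC)Cc12
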